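**Plan**

- Cuts: the O–Si bond of the protected B-ring phenol, then the bond from chroman C3 to the aryl carbon C1' (C8 of the dimethylchromene). This gives 5,7-dimethoxy-6-prenyl-2H-chromene 7 and the B-ring arylboronate 13.
- Enabling feature: in 7 the C3=C4 alkene of the pyran ring is conjugated to the A ring through C4a. An aryl–rhodium therefore places its aryl on C3 and the metal on benzylic C4, and the ring leaves no syn β-hydrogen, so the adduct is protonated and not eliminated.
- 7 is cut further at O1–C2 and C4–C4a (propargyl ether, hydroarylation), at the phenol C–O (C–H borylation/oxidation) and at C6–prenyl (ortho-lithiation). 13 is cut at C–B, then at O–CMe2 and C4–C4a of the dimethylpyran (propargyl Claisen with bromine blocking the other ortho carbon), then at O–Si.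
- Forward order: A-ring arene → phenol → pyran ring of the chroman (7); 4-bromoresorcinol → dimethylpyran ring (11) → boronate 13; union of 7 and 13; desilylation.
- Stereochemistry: the only stereocentre (C3, R) is created in the union step by the chiral rhodium catalyst (enantioface selection at C3=C4). No later step touches it.

Key step: step 9

Assumption: the sense of induction of the rhodium/bisphosphine catalyst in step 9 is fixed on the first run; the ligand antipode that delivers the aryl group to the Si face of C3 (3R product) is used and is written here as the (R)-ligand.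
Remark: simple reagents stand on the reagent lines without a number; numbers are given to species made in one operation and consumed by a later addition, not to catalytic-cycle or pericyclic-cascade intermediates.

**Route**

Step 1
Reactants: 1 1,3-dimethoxybenzene
Product: 3 1,3-dimethoxy-2-(3-methylbut-2-en-1-yl)benzene, via 2,6-dimethoxyphenyllithium 2 (not isolated)
Conditions: n-BuLi, THF, 0 °C → rt; then prenyl bromide, −78 °C → rt
Reagents that add atoms: n-butyllithium, [Li]CCCC (lithium of 2 only); prenyl bromide (1-bromo-3-methylbut-2-ene), CC(C)=CCBr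
Why: Directed ortho-metalation of the position flanked by both methoxy groups followed by SN2 alkylation of the aryllithium with the allylic bromide should give the 2-prenyl arene.

Step 2
Reactants: 3 1,3-dimethoxy-2-(3-methylbut-2-en-1-yl)benzene
Product: 5 3,5-dimethoxy-4-(3-methylbut-2-en-1-yl)phenol, via arylboronic pinacol ester 4 (not isolated)
Conditions: [Ir(OMe)(cod)]2 (1.5 mol%), dtbpy (3 mol%), B2pin2 (1.0 equiv), THF, 60 °C; then NaOH, 30% H2O2, THF/H2O, 0 °C
Reagents that add atoms: bis(pinacolato)diboron, CC1(C)OB(OC1(C)C)B1OC(C)(C)C(C)(C)O1 (boryl group of 4 only); hydrogen peroxide, OO (phenol oxygen)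
Why: Iridium-catalysed aromatic C–H borylation is sterically controlled and should take C5, the only ring C–H without an ortho substituent, and basic peroxide oxidation of the C–B bond (one-pot borylation/oxidation) then gives the phenol without touching the unactivated prenyl alkene.

Step 3
Reactants: 5 3,5-dimethoxy-4-(3-methylbut-2-en-1-yl)phenol
Product: 6 1,3-dimethoxy-2-(3-methylbut-2-en-1-yl)-5-(prop-2-yn-1-yloxy)benzene
Conditions: propargyl bromide, K2CO3, acetone, reflux
Reagents that add atoms: propargyl bromide, C#CCBr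
Why: Williamson ether synthesis of the phenoxide with the primary propargylic bromide.

Step 4
Reactants: 6 1,3-dimethoxy-2-(3-methylbut-2-en-1-yl)-5-(prop-2-yn-1-yloxy)benzene
Product: 7 5,7-dimethoxy-6-(3-methylbut-2-en-1-yl)-2H-chromene
Conditions: [JohnPhosAu(MeCN)]SbF6 (2 mol%), CH2Cl2, rt
Reagents that add atoms: none
Why: Gold(I)-catalysed intramolecular hydroarylation of the aryl propargyl ether (6-endo-dig attack of an ortho carbon on the gold-activated alkyne, then protodeauration) should close the pyran ring, and the two ortho carbons are equivalent so only one regioisomer can form.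

Step 5
Reactants: 8 4-bromoresorcinol (4-bromobenzene-1,3-diol)
Product: 9 2-bromo-5-[(triisopropylsilyl)oxy]phenol
Conditions: TIPSCl (1.0 equiv), imidazole, CH2Cl2/DMF, 0 °C
Reagents that add atoms: chlorotriisopropylsilane, CC(C)[Si](Cl)(C(C)C)C(C)C
Why: Silyl ether formation in which the bulky silyl chloride should select the unhindered hydroxyl para to bromine over the hydroxyl flanked by bromine (steric control of regioselectivity), any minor isomer being separable.

Step 6
Reactants: 9 2-bromo-5-[(triisopropylsilyl)oxy]phenol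
Product: 10 {4-bromo-3-[(2-methylbut-3-yn-2-yl)oxy]phenoxy}tri(propan-2-yl)silane
Conditions: 3-chloro-3-methylbut-1-yne, DBU, CuCl2·2H2O (1 mol%), MeCN, 0 °C
Reagents that add atoms: 3-chloro-3-methylbut-1-yne, C#CC(C)(C)Cl
Why: Copper-catalysed propargylic substitution (phenoxide attack on a copper acetylide/allenylidene formed from the tertiary propargylic chloride) is the standard route to aryl 1,1-dimethylpropargyl ethers.

Step 7
Reactants: 10 {4-bromo-3-[(2-methylbut-3-yn-2-yl)oxy]phenoxy}tri(propan-2-yl)silane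
Product: 11 [(8-bromo-2,2-dimethyl-2H-chromen-5-yl)oxy]tri(propan-2-yl)silane
Conditions: o-xylene, 140 °C
Reagents that add atoms: none
Why: Aromatic propargyl Claisen rearrangement to the only free ortho carbon (the other bears bromine), followed in the same heating by enolisation, 1,5-hydrogen shift and oxa-6π electrocyclisation, should give the 2,2-dimethyl-2H-chromene with the pyran oxygen next to the C–Br carbon.

Step 8
Reactants: 11 [(8-bromo-2,2-dimethyl-2H-chromen-5-yl)oxy]tri(propan-2-yl)silane
Product: 13 {[2,2-dimethyl-8-(4,4,5,5-tetramethyl-1,3,2-dioxaborolan-2-yl)-2H-chromen-5-yl]oxy}tri(propan-2-yl)silane, via chromen-8-yllithium 12 (not isolated)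
Conditions: n-BuLi, THF, −78 °C; then i-PrOBpin, −78 °C → rt; aqueous work-up
Reagents that add atoms: n-butyllithium, [Li]CCCC (lithium of 12 only); 2-isopropoxy-4,4,5,5-tetramethyl-1,3,2-dioxaborolane, CC(C)OB1OC(C)(C)C(C)(C)O1
Why: Bromine–lithium exchange is faster than any deprotonation at −78 °C and the aryllithium is trapped by the electrophilic borate to give the pinacol boronate.

Step 9
Reactants: 7 5,7-dimethoxy-6-(3-methylbut-2-en-1-yl)-2H-chromene; 13 B-ring pinacol boronate
Product: 14 {[8-[(3R)-5,7-dimethoxy-6-(3-methylbut-2-en-1-yl)-3,4-dihydro-2H-chromen-3-yl]-2,2-dimethyl-2H-chromen-5-yl]oxy}tri(propan-2-yl)silane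
Conditions: [RhCl(C2H4)2]2 (2.5 mol%), (R)-SEGPHOS (5.5 mol%), K3PO4 (0.5 equiv), 13 (1.5 equiv), 1,4-dioxane/H2O 10:1, 70 °C
Reagents that add atoms: none
Why: Transmetalation of 13 to the rhodium(I)–bisphosphine complex gives an aryl–rhodium species, which adds syn across the C3=C4 bond of 7 (migratory insertion; aryl to C3, rhodium to C4), and water then protonates the C4–Rh bond and returns the Rh–OH catalyst. The closest known reaction type is the rhodium-catalysed asymmetric hydroarylation of cyclic and aryl-conjugated alkenes, 2H-chromenes included, with arylboron reagents (Hayashi–Miyaura manifold). No ring is closed; the step only joins the two bicyclic halves at C3–C1'. The one new stereocentre, C3, is set under catalyst control: the chiral bisphosphine on rhodium selects the Si face of C3 (the face on which C2 → C4 → H runs anticlockwise) for aryl delivery, which corresponds to 3R. The step needs regioselectivity (aryl to C3, not to C4), which the substrate secures because only rhodium at C4 is stabilised as an η3-benzyl by the A ring, and chemoselectivity among three alkenes, secured because the prenyl double bond is unconjugated and trisubstituted and the C3=C4 bond of the B-ring chromene is screened by the gem-dimethyl group at its C2. Heck-type β-hydride loss is disfavoured because after syn addition the only β-hydrogen (H3) lies anti to rhodium on the ring.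

Step 10
Reactants: 14 silyl-protected isoflavan
Product: 15 kanzonol I, 8-[(3R)-5,7-dimethoxy-6-(3-methylbut-2-en-1-yl)-3,4-dihydro-2H-chromen-3-yl]-2,2-dimethyl-2H-chromen-5-ol
Conditions: TBAF (1.1 equiv), AcOH (1.1 equiv), THF, 0 °C
Reagents that add atoms: none
Why: Fluoride-induced cleavage of the aryl silyl ether, buffered with acetic acid, frees the phenol under conditions that leave both alkenes, the aryl methyl ethers and the C3 stereocentre untouched.

**Compound list**

1 | 1,3-dimethoxybenzene | COc1cccc(OC)c1 | starting material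
2 | 2,6-dimethoxyphenyllithium | [Li]c1c(OC)cccc1OC | intermediate (not isolated)
3 | 1,3-dimethoxy-2-(3-methylbut-2-en-1-yl)benzene | COc1cccc(OC)c1CC=C(C)C | intermediate
4 | 2-[3,5-dimethoxy-4-(3-methylbut-2-en-1-yl)phenyl]-4,4,5,5-tetramethyl-1,3,2-dioxaborolane | COc1cc(B2OC(C)(C)C(C)(C)O2)cc(OC)c1CC=C(C)C | intermediate (not isolated)
5 | 3,5-dimethoxy-4-(3-methylbut-2-en-1-yl)phenol | COc1cc(O)cc(OC)c1CC=C(C)C | intermediate
6 | 1,3-dimethoxy-2-(3-methylbut-2-en-1-yl)-5-(prop-2-yn-1-yloxy)benzene | COc1cc(OCC#C)cc(OC)c1CC=C(C)C | intermediate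
7 | 5,7-dimethoxy-6-(3-methylbut-2-en-1-yl)-2H-chromene | COc1cc2OCC=Cc2c(OC)c1CC=C(C)C | intermediate
8 | 4-bromoresorcinol (4-bromobenzene-1,3-diol) | Oc1ccc(Br)c(O)c1 | starting material
9 | 2-bromo-5-[(triisopropylsilyl)oxy]phenol | Oc1cc(O[Si](C(C)C)(C(C)C)C(C)C)ccc1Br | intermediate
10 | {4-bromo-3-[(2-methylbut-3-yn-2-yl)oxy]phenoxy}tri(propan-2-yl)silane | C#CC(C)(C)Oc1cc(O[Si](C(C)C)(C(C)C)C(C)C)ccc1Br | intermediate
11 | [(8-bromo-2,2-dimethyl-2H-chromen-5-yl)oxy]tri(propan-2-yl)silane | Brc1ccc(O[Si](C(C)C)(C(C)C)C(C)C)c2C=CC(C)(C)Oc12 | intermediate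
12 | {2,2-dimethyl-5-[(triisopropylsilyl)oxy]-2H-chromen-8-yl}lithium | [Li]c1ccc(O[Si](C(C)C)(C(C)C)C(C)C)c2C=CC(C)(C)Oc12 | intermediate (not isolated)
13 | {[2,2-dimethyl-8-(4,4,5,5-tetramethyl-1,3,2-dioxaborolan-2-yl)-2H-chromen-5-yl]oxy}tri(propan-2-yl)silane | CC1(C)OB(OC1(C)C)c1ccc(O[Si](C(C)C)(C(C)C)C(C)C)c2C=CC(C)(C)Oc12 | intermediate
14 | {[8-[(3R)-5,7-dimethoxy-6-(3-methylbut-2-en-1-yl)-3,4-dihydro-2H-chromen-3-yl]-2,2-dimethyl-2H-chromen-5-yl]oxy}tri(propan-2-yl)silane | COc1cc2c(c(OC)c1CC=C(C)C)C[C@H](c1ccc(O[Si](C(C)C)(C(C)C)C(C)C)c3c1OC(C)(C)C=C3)CO2 | intermediate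
15 | kanzonol I, 8-[(3R)-5,7-dimethoxy-6-(3-methylbut-2-en-1-yl)-3,4-dihydro-2H-chromen-3-yl]-2,2-dimethyl-2H-chromen-5-ol | COc1cc2c(c(OC)c1CC=C(C)C)C[C@H](c1ccc(O)c3c1OC(C)(C)C=C3)CO2 | target

**Step count**

Total: 10 steps. Longest linear sequence: 6 steps (1 → 3 → 5 → 6 → 7 → 14 → 15; the branch from 8 is equally long).

**Steps most likely to fail**

Step 9. Carborhodation of the electron-rich alkene, which is flanked by the peri-methoxy group, may be slower than protodeboronation of the ortho-alkoxy arylboronate. A 1,4-rhodium shift onto the new aryl ring may lead to over-arylation, and facial selectivity may be insufficient. The fallback builds the same C3–C1' bond by lithiation–borylation with aryl 1,2-migration; it sets out from 5 and 13 and returns at 14. Phenol 5 is protected as its methoxymethyl ether F1 (MOMCl, i-Pr2NEt, CH2Cl2). Ortho-lithiation next to the OMOM group (n-BuLi, THF, 0 °C) gives the aryllithium F2, which opens ethylene oxide (BF3·OEt2, −78 °C) to the 2-arylethanol F3. Carbamoylation (i-Pr2NCOCl, Et3N, CH2Cl2, reflux) gives the N,N-diisopropylcarbamate F4. Sparteine-mediated asymmetric deprotonation (s-BuLi, (−)-sparteine, Et2O, −78 °C, removal of the pro-S hydrogen) gives the (S)-α-lithio carbamate F5, which is trapped by 13 with retention to the lithium boronate complex F6. On warming with MgBr2·OEt2 the B-ring aryl group migrates from boron to carbon with inversion and expels the carbamate. This gives the (R)-secondary boronic ester F7, which already holds the C3–C1' bond and the stereocentre. Matteson homologation (BrCH2Cl, n-BuLi, THF, −78 °C → rt) inserts C2 and gives the primary boronic ester F8, which is oxidised in the same flask (NaOH, H2O2) to the primary alcohol F9. Removal of the MOM group (cat. HCl, MeOH, 40 °C; the aryl silyl ether should stay) gives the phenol–alcohol F10. Mitsunobu cyclisation (PPh3, DIAD, THF, 0 °C) closes O1–C2 and gives 14.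

Step 2. Hydroboration or isomerisation of the prenyl double bond by iridium hydride and pinacolborane may compete with aromatic C–H borylation. The fallback installs the oxygen before the alkene; it sets out from 1 and returns at 5. C–H borylation of 1 at C5 (same catalyst) gives the arylboronate F11, which is oxidised (NaOH, H2O2) to 3,5-dimethoxyphenol F12 (also purchasable). Silylation (TIPSCl, imidazole) gives the silyl ether F13. Lithiation between the two methoxy groups (n-BuLi, THF, 0 °C; the bulky silyloxy group does not direct and screens its own ortho positions) gives the aryllithium F14, which is alkylated with prenyl bromide to the prenylated silyl ether F15. TBAF then gives 5.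

Step 4. Competing 5-exo closure to a benzofuran and gold- or acid-induced oligomerisation of the very electron-rich 2H-chromene may erode the step. The fallback forms the pyran ring by C–C bond formation under basic conditions; it sets out from 5 and returns at 7. Magnesium-mediated ortho-formylation of 5 (MgCl2, Et3N, paraformaldehyde, MeCN, reflux; both ortho positions are equivalent) gives the salicylaldehyde F16. A Schweizer reaction with vinyltriphenylphosphonium bromide (K2CO3, DMF, 80 °C; phenoxide conjugate addition, then intramolecular Wittig reaction) closes O1–C2, forms C3=C4 and gives 7.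

**Further compounds**

F1 | step 9 | 1,3-dimethoxy-5-(methoxymethoxy)-2-(3-methylbut-2-en-1-yl)benzene | COCOc1cc(OC)c(CC=C(C)C)c(OC)c1
F2 | step 9 | [2,4-dimethoxy-6-(methoxymethoxy)-3-(3-methylbut-2-en-1-yl)phenyl]lithium | COCOc1cc(OC)c(CC=C(C)C)c(OC)c1[Li]
F3 | step 9 | 2-[2,4-dimethoxy-6-(methoxymethoxy)-3-(3-methylbut-2-en-1-yl)phenyl]ethan-1-ol | COCOc1cc(OC)c(CC=C(C)C)c(OC)c1CCO
F4 | step 9 | 2-[2,4-dimethoxy-6-(methoxymethoxy)-3-(3-methylbut-2-en-1-yl)phenyl]ethyl N,N-di(propan-2-yl)carbamate | COCOc1cc(OC)c(CC=C(C)C)c(OC)c1CCOC(=O)N(C(C)C)C(C)C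
F5 | step 9 | (1S)-1-lithio-2-[2,4-dimethoxy-6-(methoxymethoxy)-3-(3-methylbut-2-en-1-yl)phenyl]ethyl N,N-di(propan-2-yl)carbamate | COCOc1cc(OC)c(CC=C(C)C)c(OC)c1C[C@H]([Li])OC(=O)N(C(C)C)C(C)C
F6 | step 9 | lithium (S)-boronate complex of F5 with 13 (B-aryl, B-alkyl pinacol borate) | COCOc1cc(OC)c(CC=C(C)C)c(OC)c1C[C@H]([B-]1(OC(C)(C)C(C)(C)O1)c1ccc(O[Si](C(C)C)(C(C)C)C(C)C)c2C=CC(C)(C)Oc12)OC(=O)N(C(C)C)C(C)C.[Li+]
F7 | step 9 | (R)-secondary boronic ester, 2-{(1R)-2-[2,4-dimethoxy-6-(methoxymethoxy)-3-prenylphenyl]-1-[2,2-dimethyl-5-(triisopropylsilyloxy)-2H-chromen-8-yl]ethyl}-4,4,5,5-tetramethyl-1,3,2-dioxaborolane | COCOc1cc(OC)c(CC=C(C)C)c(OC)c1C[C@@H](B1OC(C)(C)C(C)(C)O1)c1ccc(O[Si](C(C)C)(C(C)C)C(C)C)c2C=CC(C)(C)Oc12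
F8 | step 9 | (R)-primary boronic ester, 2-{(2R)-3-[2,4-dimethoxy-6-(methoxymethoxy)-3-prenylphenyl]-2-[2,2-dimethyl-5-(triisopropylsilyloxy)-2H-chromen-8-yl]propyl}-4,4,5,5-tetramethyl-1,3,2-dioxaborolane | COCOc1cc(OC)c(CC=C(C)C)c(OC)c1C[C@@H](CB1OC(C)(C)C(C)(C)O1)c1ccc(O[Si](C(C)C)(C(C)C)C(C)C)c2C=CC(C)(C)Oc12
F9 | step 9 | (2R)-3-[2,4-dimethoxy-6-(methoxymethoxy)-3-prenylphenyl]-2-[2,2-dimethyl-5-(triisopropylsilyloxy)-2H-chromen-8-yl]propan-1-ol | COCOc1cc(OC)c(CC=C(C)C)c(OC)c1C[C@@H](CO)c1ccc(O[Si](C(C)C)(C(C)C)C(C)C)c2C=CC(C)(C)Oc12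
F10 | step 9 | 2-{(2R)-2-[2,2-dimethyl-5-(triisopropylsilyloxy)-2H-chromen-8-yl]-3-hydroxypropyl}-3,5-dimethoxy-4-(3-methylbut-2-en-1-yl)phenol | Oc1cc(OC)c(CC=C(C)C)c(OC)c1C[C@@H](CO)c1ccc(O[Si](C(C)C)(C(C)C)C(C)C)c2C=CC(C)(C)Oc12
F11 | step 2 | 2-(3,5-dimethoxyphenyl)-4,4,5,5-tetramethyl-1,3,2-dioxaborolane | COc1cc(cc(OC)c1)B1OC(C)(C)C(C)(C)O1
F12 | step 2 | 3,5-dimethoxyphenol | COc1cc(O)cc(OC)c1
F13 | step 2 | (3,5-dimethoxyphenoxy)tri(propan-2-yl)silane | COc1cc(O[Si](C(C)C)(C(C)C)C(C)C)cc(OC)c1
F14 | step 2 | {2,6-dimethoxy-4-[(triisopropylsilyl)oxy]phenyl}lithium | [Li]c1c(OC)cc(O[Si](C(C)C)(C(C)C)C(C)C)cc1OC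
F15 | step 2 | [3,5-dimethoxy-4-(3-methylbut-2-en-1-yl)phenoxy]tri(propan-2-yl)silane | COc1cc(O[Si](C(C)C)(C(C)C)C(C)C)cc(OC)c1CC=C(C)C
F16 | step 4 | 6-hydroxy-2,4-dimethoxy-3-(3-methylbut-2-en-1-yl)benzaldehyde | O=Cc1c(O)cc(OC)c(CC=C(C)C)c1OC
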